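**Plan**

- Numbering used here: ring A = C1–C5 plus C10 (C3 carbinol, C4 gem-dimethyl); ring B = C5–C10 (C6=C7, C8=C12 methylene, C9 bearing C11H2–O–aryl, C10 bearing methyl).
- Retrosynthesis, first cut: the C11–O aryl ether (Mitsunobu with umbelliferone). Second cut: both ring B bonds C5–C10 and C8–C9 in one retro-[4+2].
- Enabling feature: the cross-conjugated diene of ring B (ring olefin C6=C7 beside the exocyclic C8=C12), flanked by ester-level C9/C11 and the methyl-bearing quaternary C10, is the retron of a vinylallene Diels–Alder reaction; C1–C4 of ring A is the tether.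
- The acyclic precursor is cut at C7–C8 (vinyl iodide plus allenylstannane), at C5=C6 (Takai), at C3–C4 (Mukaiyama aldol), and goes back to methyl geranate cleaved at its distal olefin.
- Forward: the chain is built linearly, rings A and B arise together in the one cycloaddition, then ester to CH2OH, etherification and desilylation.
- Stereochemistry: C3 from the enantioselective aldol; C5, C9 and C10 from C3 (equatorial silyloxy group on a chair tether), the (E)-enoate (methyl and C11 cis) and ester-endo closure (trans fusion).

Key step: step 9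

Assumption: methyl geranate is used as the pure (2E) isomer (any (2Z) isomer is removed first), because this olefin geometry becomes the C9/C10 relationship.

**Step 1**
Reactants: 1 2-methylpropanoyl chloride; 2 ethanethiol
Product: 3 S-ethyl 2-methylpropanethioate
Conditions: Et3N, CH2Cl2, 0 °C → rt
Reagents that add atoms: none
Why: Nucleophilic acyl substitution of the acid chloride by the thiol (Schotten–Baumann-type acylation) gives the thioester, and no stereocentre is involved.

**Step 2**
Reactants: 3 S-ethyl 2-methylpropanethioate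
Product: 4 {[1-(ethylsulfanyl)-2-methylprop-1-en-1-yl]oxy}(trimethyl)silane
Conditions: LDA, TMSCl, THF, −78 °C → rt
Reagents that add atoms: chlorotrimethylsilane, C[Si](C)(C)Cl
Why: Enolisation with LDA and O-silylation by TMSCl (silyl enol ether formation) should give the ketene silyl S,O-acetal, whose symmetric dimethyl terminus removes any E/Z question.

**Step 3**
Reactants: 5 methyl (2E)-3,7-dimethylocta-2,6-dienoate (methyl geranate)
Product: 7 methyl (2E)-3-methyl-6-oxohex-2-enoate, via epoxy ester 6 (not isolated)
Conditions: mCPBA, CH2Cl2, 0 °C; then H5IO6, THF/H2O, 0 °C → rt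
Reagents that add atoms: 3-chloroperoxybenzoic acid (mCPBA), O=C(OO)c1cccc(Cl)c1
Why: Prilezhaev epoxidation should pick the electron-rich distal olefin over the deactivated enoate, and periodic acid then hydrolyses the epoxide and cleaves the diol (Malaprade-type glycol cleavage) to the aldehyde with the (2E)-enoate intact.

**Step 4**
Reactants: 7 methyl (2E)-3-methyl-6-oxohex-2-enoate; 4 {[1-(ethylsulfanyl)-2-methylprop-1-en-1-yl]oxy}(trimethyl)silane
Product: 9 methyl (2E,6R)-8-(ethylsulfanyl)-6-hydroxy-3,7,7-trimethyl-8-oxooct-2-enoate, via TMS ether 8 (not isolated)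
Conditions: N-Ts-L-valine, BH3·THF, CH2Cl2, −78 °C; then 1 M HCl, THF, rt
Reagents that add atoms: none
Why: In this enantioselective Mukaiyama aldol addition (Kiyooka variant) the aldehyde bound to the valine-derived oxazaborolidinone should be attacked from the face left open by the isopropyl group, which is expected to set the (6R) carbinol (future C3) from the L-valine promoter (the D-valine promoter is the remedy if the sense proves opposite), while the dimethyl nucleophile makes the C4 quaternary carbon without a second stereocentre and the thioester keeps this carbonyl distinguishable from the methyl enoate.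

**Step 5**
Reactants: 9 methyl (2E,6R)-8-(ethylsulfanyl)-6-hydroxy-3,7,7-trimethyl-8-oxooct-2-enoate
Product: 10 methyl (2E,6R)-8-(ethylsulfanyl)-3,7,7-trimethyl-8-oxo-6-[(triethylsilyl)oxy]oct-2-enoate
Conditions: TESOTf, 2,6-lutidine, CH2Cl2, −78 → 0 °C
Reagents that add atoms: triethylsilyl trifluoromethanesulfonate, CC[Si](CC)(CC)OS(=O)(=O)C(F)(F)F
Why: Silyl ether protection of the hindered secondary alcohol blocks retro-aldol cleavage, keeps this hydroxyl out of the later Mitsunobu reaction and gives C3 the bulky group that steers the cycloaddition.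

**Step 6**
Reactants: 10 methyl (2E,6R)-8-(ethylsulfanyl)-3,7,7-trimethyl-8-oxo-6-[(triethylsilyl)oxy]oct-2-enoate
Product: 11 methyl (2E,6R)-3,7,7-trimethyl-8-oxo-6-[(triethylsilyl)oxy]oct-2-enoate
Conditions: Et3SiH, 10% Pd/C, acetone, rt
Reagents that add atoms: none
Why: In the Fukuyama reduction palladium inserts into the acyl–sulfur bond and the silane delivers hydride to the acyl group, so the thioester should give the non-enolisable aldehyde while the methyl enoate and the silyl ether are untouched.

**Step 7**
Reactants: 11 methyl (2E,6R)-3,7,7-trimethyl-8-oxo-6-[(triethylsilyl)oxy]oct-2-enoate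
Product: 12 methyl (2E,6R,8E)-9-iodo-3,7,7-trimethyl-6-[(triethylsilyl)oxy]nona-2,8-dienoate
Conditions: CHI3, CrCl2, THF/dioxane, 0 °C → rt
Reagents that add atoms: iodoform, IC(I)I
Why: In the Takai olefination the geminal dichromium reagent from iodoform adds to the aldehyde and eliminates to the (E)-vinyl iodide, the E preference being reinforced by the quaternary neighbour, and the ester is inert to the organochromium reagent.

**Step 8**
Reactants: 12 methyl (2E,6R,8E)-9-iodo-3,7,7-trimethyl-6-[(triethylsilyl)oxy]nona-2,8-dienoate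
Product: 13 methyl (2E,6R,8E)-3,7,7-trimethyl-6-[(triethylsilyl)oxy]dodeca-2,8,10,11-tetraenoate
Conditions: allenylSnBu3, Pd2(dba)3 (cat.), P(2-furyl)3, LiCl, DMF, rt, dark
Reagents that add atoms: tributyl(propa-1,2-dien-1-yl)stannane, C=C=C[Sn](CCCC)(CCCC)CCCC
Why: In this Stille coupling zerovalent palladium adds to the vinyl iodide with retention of the (E) geometry, the allenyl group is transferred from tin at its tin-bearing carbon and reductive elimination should give the 1-substituted vinylallene, which is kept cold and dilute until the next step.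

**Step 9**
Reactants: 13 methyl (2E,6R,8E)-3,7,7-trimethyl-6-[(triethylsilyl)oxy]dodeca-2,8,10,11-tetraenoate
Product: 14 methyl (1R,4aS,6R,8aR)-5,5,8a-trimethyl-2-methylidene-6-[(triethylsilyl)oxy]-1,2,4a,5,6,7,8,8a-octahydronaphthalene-1-carboxylate
Conditions: PhMe (0.01 M), BHT (cat.), 100 °C, sealed tube, Ar
Reagents that add atoms: none
Why: A concerted, asynchronous thermal [4+2] cycloaddition in which the vinylallene (C5=C6–C7=C8, C8 being the central allene carbon) is the diene and the (E)-β-methyl enoate C9=C10 the dienophile; the closest known reaction type is the intramolecular Diels–Alder reaction of vinylallenes, which are unusually reactive dienes. Ring B closes as the new cyclohexene through the C5–C10 and C8–C9 bonds (suprafacial on both partners, leaving C6=C7 in the ring and the untouched outer allene bond as the C8=C12 methylene), and ring A closes at the same moment as the fused six-membered tether ring (type 1 mode, four-carbon tether C1–C4, chair-like) through the C5–C10 bond alone. C9 and C10 are set relative to each other by the (E) geometry of the enoate, which keeps the C10 methyl and the ester cis, and C5 is set trans to the C10 methyl by the (E)-diene reacting through the ester-endo, tether-anti transition state that leads to the trans-fused decalin. The absolute sense should follow from C3, whose OSiEt3 group is expected to sit equatorial on the chair-like tether, so that the (R) centre delivers the (1R,4aS,8aR) array. The step needs periselectivity (the conjugated allene π bond, not a [2+2] at the outer one), trans over cis fusion and one diene face; the tether length fixes the pairing of the termini, the C4 gem-dimethyl group removes the hydrogens needed for a [1,5]-H shift of the vinylallene and favours the reactive rotamer (Thorpe–Ingold effect), and high dilution with BHT suppresses dimerisation.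

**Step 10**
Reactants: 14 methyl (1R,4aS,6R,8aR)-5,5,8a-trimethyl-2-methylidene-6-[(triethylsilyl)oxy]-1,2,4a,5,6,7,8,8a-octahydronaphthalene-1-carboxylate
Product: 15 [(1R,4aS,6R,8aR)-5,5,8a-trimethyl-2-methylidene-6-[(triethylsilyl)oxy]-1,2,4a,5,6,7,8,8a-octahydronaphthalen-1-yl]methanol
Conditions: DIBAL-H, CH2Cl2, −78 → 0 °C; Rochelle salt work-up
Reagents that add atoms: none
Why: Hydride reduction of the ester with the Lewis acidic, non-basic DIBAL-H should give the primary alcohol without deprotonating the doubly allylic C9–H, so C9 is not epimerised and the diene is not moved into conjugation.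

**Step 11**
Reactants: 15 [(1R,4aS,6R,8aR)-5,5,8a-trimethyl-2-methylidene-6-[(triethylsilyl)oxy]-1,2,4a,5,6,7,8,8a-octahydronaphthalen-1-yl]methanol; 16 7-hydroxy-2H-chromen-2-one (umbelliferone)
Product: 17 7-{[(1R,4aS,6R,8aR)-5,5,8a-trimethyl-2-methylidene-6-[(triethylsilyl)oxy]-1,2,4a,5,6,7,8,8a-octahydronaphthalen-1-yl]methoxy}-2H-chromen-2-one
Conditions: PPh3, DIAD, THF, 0 °C → rt
Reagents that add atoms: none
Why: In the Mitsunobu etherification the acidic phenol protonates the betaine and its phenoxide displaces the oxyphosphonium group at the primary C11 (SN2), so no stereocentre is touched and the lactone stays closed under the neutral conditions.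

**Step 12**
Reactants: 17 7-{[(1R,4aS,6R,8aR)-5,5,8a-trimethyl-2-methylidene-6-[(triethylsilyl)oxy]-1,2,4a,5,6,7,8,8a-octahydronaphthalen-1-yl]methoxy}-2H-chromen-2-one
Product: 18 7-{[(1R,4aS,6R,8aR)-6-hydroxy-5,5,8a-trimethyl-2-methylidene-1,2,4a,5,6,7,8,8a-octahydronaphthalen-1-yl]methoxy}-2H-chromen-2-one
Conditions: HF·pyridine, pyridine, THF, 0 °C → rt
Reagents that add atoms: none
Why: Fluoride-driven cleavage of the triethylsilyl ether under pyridine-buffered conditions should free the C3 hydroxyl without acid-promoted isomerisation of the cross-conjugated diene or opening of the coumarin.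

**Compound list**

1 | 2-methylpropanoyl chloride | CC(C)C(=O)Cl | starting material
2 | ethanethiol | CCS | starting material
3 | S-ethyl 2-methylpropanethioate | CCSC(=O)C(C)C | intermediate
4 | {[1-(ethylsulfanyl)-2-methylprop-1-en-1-yl]oxy}(trimethyl)silane | CCSC(O[Si](C)(C)C)=C(C)C | intermediate
5 | methyl (2E)-3,7-dimethylocta-2,6-dienoate (methyl geranate) | COC(=O)/C=C(\C)CCC=C(C)C | starting material
6 | methyl (2E)-5-(3,3-dimethyloxiran-2-yl)-3-methylpent-2-enoate (racemic epoxide, not isolated) | COC(=O)/C=C(\C)CCC1OC1(C)C | intermediate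
7 | methyl (2E)-3-methyl-6-oxohex-2-enoate | COC(=O)/C=C(\C)CCC=O | intermediate
8 | methyl (2E,6R)-8-(ethylsulfanyl)-3,7,7-trimethyl-8-oxo-6-[(trimethylsilyl)oxy]oct-2-enoate (not isolated) | CCSC(=O)C(C)(C)[C@H](O[Si](C)(C)C)CC/C(C)=C/C(=O)OC | intermediate
9 | methyl (2E,6R)-8-(ethylsulfanyl)-6-hydroxy-3,7,7-trimethyl-8-oxooct-2-enoate | CCSC(=O)C(C)(C)[C@H](O)CC/C(C)=C/C(=O)OC | intermediate
10 | methyl (2E,6R)-8-(ethylsulfanyl)-3,7,7-trimethyl-8-oxo-6-[(triethylsilyl)oxy]oct-2-enoate | CCSC(=O)C(C)(C)[C@H](O[Si](CC)(CC)CC)CC/C(C)=C/C(=O)OC | intermediate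
11 | methyl (2E,6R)-3,7,7-trimethyl-8-oxo-6-[(triethylsilyl)oxy]oct-2-enoate | O=CC(C)(C)[C@H](O[Si](CC)(CC)CC)CC/C(C)=C/C(=O)OC | intermediate
12 | methyl (2E,6R,8E)-9-iodo-3,7,7-trimethyl-6-[(triethylsilyl)oxy]nona-2,8-dienoate | I/C=C/C(C)(C)[C@H](O[Si](CC)(CC)CC)CC/C(C)=C/C(=O)OC | intermediate
13 | methyl (2E,6R,8E)-3,7,7-trimethyl-6-[(triethylsilyl)oxy]dodeca-2,8,10,11-tetraenoate | C=C=C/C=C/C(C)(C)[C@H](O[Si](CC)(CC)CC)CC/C(C)=C/C(=O)OC | intermediate
14 | methyl (1R,4aS,6R,8aR)-5,5,8a-trimethyl-2-methylidene-6-[(triethylsilyl)oxy]-1,2,4a,5,6,7,8,8a-octahydronaphthalene-1-carboxylate | C=C1C=C[C@@H]2C(C)(C)[C@H](O[Si](CC)(CC)CC)CC[C@@]2(C)[C@@H]1C(=O)OC | intermediate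
15 | [(1R,4aS,6R,8aR)-5,5,8a-trimethyl-2-methylidene-6-[(triethylsilyl)oxy]-1,2,4a,5,6,7,8,8a-octahydronaphthalen-1-yl]methanol | C=C1C=C[C@@H]2C(C)(C)[C@H](O[Si](CC)(CC)CC)CC[C@@]2(C)[C@@H]1CO | intermediate
16 | 7-hydroxy-2H-chromen-2-one (umbelliferone) | Oc1ccc2ccc(=O)oc2c1 | starting material
17 | 7-{[(1R,4aS,6R,8aR)-5,5,8a-trimethyl-2-methylidene-6-[(triethylsilyl)oxy]-1,2,4a,5,6,7,8,8a-octahydronaphthalen-1-yl]methoxy}-2H-chromen-2-one | C=C1C=C[C@@H]2C(C)(C)[C@H](O[Si](CC)(CC)CC)CC[C@@]2(C)[C@@H]1COc1ccc2ccc(=O)oc2c1 | intermediate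
18 | 7-{[(1R,4aS,6R,8aR)-6-hydroxy-5,5,8a-trimethyl-2-methylidene-1,2,4a,5,6,7,8,8a-octahydronaphthalen-1-yl]methoxy}-2H-chromen-2-one | C=C1C=C[C@@H]2C(C)(C)[C@H](O)CC[C@@]2(C)[C@@H]1COc1ccc2ccc(=O)oc2c1 | target

**Count**

Total steps: 12. Longest linear sequence: 11 steps (steps 1, 2 and 4–12; the methyl geranate branch, step 3, joins at step 4).

**Steps most likely to fail**

Step 9. The remote C3 silyloxy group may give poor facial control, and cis-fused (ester-exo) closure may compete at the temperature a trisubstituted enoate needs. The fallback sets out from 13 and moves the dienophile to the aldehyde level so that a Lewis acid can drive a tighter, carbonyl-endo closure at low temperature. DIBAL-H (CH2Cl2, −78 °C) should give the allylic alcohol (2E,6R,8E)-3,7,7-trimethyl-6-[(triethylsilyl)oxy]dodeca-2,8,10,11-tetraen-1-ol F1. MnO2 (CH2Cl2, rt) should then give the enal (2E,6R,8E)-3,7,7-trimethyl-6-[(triethylsilyl)oxy]dodeca-2,8,10,11-tetraenal F2. Me2AlCl (CH2Cl2, −78 °C) should close it in a Lewis-acid-promoted intramolecular Diels–Alder reaction to (1R,4aS,6R,8aR)-5,5,8a-trimethyl-2-methylidene-6-[(triethylsilyl)oxy]-1,2,4a,5,6,7,8,8a-octahydronaphthalene-1-carbaldehyde F3. NaBH4 (MeOH, 0 °C) reduces this to 15, where the route is rejoined.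

Step 8. The tin-to-palladium transfer may lose allenyl versus propargyl regiocontrol, and the vinylallene may oligomerise during the coupling. The fallback sets out from 11 and reverses the polarity of the coupling. A Takai–Utimoto boron olefination (Cl2CHB(pin), CrCl2, LiI, THF) should give methyl (2E,6R,8E)-3,7,7-trimethyl-9-(4,4,5,5-tetramethyl-1,3,2-dioxaborolan-2-yl)-6-[(triethylsilyl)oxy]nona-2,8-dienoate F4. Pd(PPh3)4 with methyl prop-2-yn-1-yl carbonate (THF, 50 °C) then forms an allenylpalladium methoxide by SN2'-type oxidative addition, which takes the alkenyl group from boron (Suzuki–Miyaura coupling) and gives 13, where the route is rejoined.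

Step 11. Activation of the hindered, β-branched primary alcohol may be slow, and the oxyphosphonium intermediate may eliminate across the doubly allylic C9–H. The fallback sets out from 15 and leaves the C11–O bond intact by making the aryl partner the electrophile. Palladium-catalysed C–O cross-coupling with 7-bromo-2H-chromen-2-one ([(allyl)PdCl]2, RockPhos, Cs2CO3, PhMe, 90 °C) should give 17 directly, where the route is rejoined; this fallback makes no new compound (F0).

**Further compounds**

F1 | step 9 | (2E,6R,8E)-3,7,7-trimethyl-6-[(triethylsilyl)oxy]dodeca-2,8,10,11-tetraen-1-ol | C=C=C/C=C/C(C)(C)[C@H](O[Si](CC)(CC)CC)CC/C(C)=C/CO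
F2 | step 9 | (2E,6R,8E)-3,7,7-trimethyl-6-[(triethylsilyl)oxy]dodeca-2,8,10,11-tetraenal | C=C=C/C=C/C(C)(C)[C@H](O[Si](CC)(CC)CC)CC/C(C)=C/C=O
F3 | step 9 | (1R,4aS,6R,8aR)-5,5,8a-trimethyl-2-methylidene-6-[(triethylsilyl)oxy]-1,2,4a,5,6,7,8,8a-octahydronaphthalene-1-carbaldehyde | C=C1C=C[C@@H]2C(C)(C)[C@H](O[Si](CC)(CC)CC)CC[C@@]2(C)[C@@H]1C=O
F4 | step 8 | methyl (2E,6R,8E)-3,7,7-trimethyl-9-(4,4,5,5-tetramethyl-1,3,2-dioxaborolan-2-yl)-6-[(triethylsilyl)oxy]nona-2,8-dienoate | CC1(C)OB(OC1(C)C)/C=C/C(C)(C)[C@H](O[Si](CC)(CC)CC)CC/C(C)=C/C(=O)OC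
F0 | step 11 | none | none
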